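**Assumption:** the SMILES carries no stereodescriptors and the molecule has no stereocentre; the tetra-ortho-oxygenated biaryl axis is treated as configurationally unspecified, so no asymmetric step is needed.

**Retrosynthetic overview**
- Triumbelletin ⇐ its 7,7'-diacetate ⇐ Perkin-type aldol condensation forming C3–C4 of the central coumarin (coumarin B) from a biaryl salicylaldehyde and (coumarin-7-yloxy)acetic acid.
- The acid ⇐ umbelliferone + tert-butyl bromoacetate (coumarin A bought intact).
- The biaryl aldehyde ⇐ Suzuki–Miyaura coupling of 8-iodo-7-methoxycoumarin (coumarin C intact, from umbelliferone) with a 3-(dioxolanyl)-2,6-dimethoxyphenyl boronate (from 2,4-dimethoxybenzaldehyde by ortho-lithiation), then acetal hydrolysis and demethylation.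
- Ring order: coumarins A and C are preformed; the biaryl bond comes next; the pyranone ring of coumarin B is closed last, in the condensation.

**Route**

Step 1
Reactants: 1 umbelliferone (7-hydroxy-2H-chromen-2-one)
Product: 2 7-hydroxy-8-iodo-2H-chromen-2-one
Conditions: I2 (1.0 equiv)/KI in H2O added dropwise to 1 in 20% aq NH3, 0 °C to rt; then dilute H2SO4 to pH 3, recrystallise
Reagents that add atoms: iodine, II
Why: Electrophilic aromatic iodination of the phenoxide, in which C8 (ortho to the 7-oxygen and flanked by the ring oxygen) is the most nucleophilic position of a 7-hydroxycoumarin.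

Step 2
Reactants: 2 7-hydroxy-8-iodo-2H-chromen-2-one
Product: 3 8-iodo-7-methoxy-2H-chromen-2-one
Conditions: MeI (1.5 equiv), K2CO3, acetone, reflux
Reagents that add atoms: iodomethane, CI
Why: Williamson ether synthesis on an acidic phenol, giving a protecting group that tolerates the cross-coupling and the aqueous acid that follow.

Step 3
Reactants: 4 2,4-dimethoxybenzaldehyde
Product: 5 2-(2,4-dimethoxyphenyl)-1,3-dioxolane
Conditions: ethylene glycol (3 equiv), pTsOH·H2O (cat.), toluene, Dean–Stark reflux; Et3N quench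
Reagents that add atoms: ethylene glycol, OCCO
Why: Acid-catalysed acetalisation driven by azeotropic water removal masks the aldehyde against the organolithium of the next step.

Step 4
Reactants: 5 2-(2,4-dimethoxyphenyl)-1,3-dioxolane
Product: 7 2-[3-(1,3-dioxolan-2-yl)-2,6-dimethoxyphenyl]-4,4,5,5-tetramethyl-1,3,2-dioxaborolane, via aryllithium 6 (not isolated)
Conditions: n-BuLi (1.2 equiv), THF, 0 °C to rt, 2 h; then 2-isopropoxy-4,4,5,5-tetramethyl-1,3,2-dioxaborolane, −78 °C to rt; aq NH4Cl
Reagents that add atoms: 2-isopropoxy-4,4,5,5-tetramethyl-1,3,2-dioxaborolane, CC(C)OB1OC(C)(C)C(C)(C)O1; n-butyllithium, [Li]CCCC (lithium stays only in 6)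
Why: Directed ortho-metalation occurs at the position between the two methoxy groups (doubly activated), and the aryllithium is trapped by the borate ester in a standard borylation.

Step 5
Reactants: 3 8-iodo-7-methoxy-2H-chromen-2-one; 7 2-[3-(1,3-dioxolan-2-yl)-2,6-dimethoxyphenyl]-4,4,5,5-tetramethyl-1,3,2-dioxaborolane (1.5 equiv)
Product: 8 8-[3-(1,3-dioxolan-2-yl)-2,6-dimethoxyphenyl]-7-methoxy-2H-chromen-2-one
Conditions: Pd(OAc)2 (5 mol%), SPhos (2-dicyclohexylphosphino-2',6'-dimethoxybiphenyl, 10 mol%), K3PO4 (3 equiv), toluene/H2O 10:1, degassed, 100 °C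
Reagents that add atoms: none
Why: Suzuki–Miyaura coupling with a bulky electron-rich biarylphosphine, the ligand class that makes tetra-ortho-alkoxy biaryls from 2,6-dialkoxyaryl boron reagents and leaves the lactone and acetal untouched.

Step 6
Reactants: 8 8-[3-(1,3-dioxolan-2-yl)-2,6-dimethoxyphenyl]-7-methoxy-2H-chromen-2-one
Product: 9 2,4-dimethoxy-3-(7-methoxy-2-oxo-2H-chromen-8-yl)benzaldehyde
Conditions: 1 M aq HCl, THF, rt
Reagents that add atoms: water, O
Why: Acid-catalysed acetal hydrolysis is fast for this electron-rich aryl dioxolane and also re-closes any lactone opened under the basic coupling.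

Step 7
Reactants: 9 2,4-dimethoxy-3-(7-methoxy-2-oxo-2H-chromen-8-yl)benzaldehyde
Product: 10 2,4-dihydroxy-3-(7-hydroxy-2-oxo-2H-chromen-8-yl)benzaldehyde
Conditions: BBr3 (8 equiv), CH2Cl2, −78 °C to rt, 16 h; then ice/H2O
Reagents that add atoms: none
Why: Lewis-acid ether cleavage (BBr3 demethylation) removes all three aryl methyl ethers, hindered ones included, while the lactone and the aldehyde are recovered on aqueous work-up.

Step 8
Reactants: 1 umbelliferone; 11 tert-butyl bromoacetate
Product: 12 tert-butyl 2-[(2-oxo-2H-chromen-7-yl)oxy]acetate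
Conditions: K2CO3, acetone, reflux
Reagents that add atoms: none
Why: Williamson O-alkylation of the phenol with an activated primary bromide.

Step 9
Reactants: 12 tert-butyl 2-[(2-oxo-2H-chromen-7-yl)oxy]acetate
Product: 13 2-[(2-oxo-2H-chromen-7-yl)oxy]acetic acid
Conditions: TFA/CH2Cl2 1:2, rt
Reagents that add atoms: none
Why: Acidolysis of the tert-butyl ester (loss of isobutene) frees the acid without the aqueous base that would open the lactone.

Step 10
Reactants: 10 2,4-dihydroxy-3-(7-hydroxy-2-oxo-2H-chromen-8-yl)benzaldehyde; 13 2-[(2-oxo-2H-chromen-7-yl)oxy]acetic acid (1.3 equiv)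
Product: 16 7-acetoxy-8-(7-acetoxy-2-oxo-2H-chromen-8-yl)-3-[(2-oxo-2H-chromen-7-yl)oxy]-2H-chromen-2-one (triumbelletin diacetate), via tri-O-acetyl aldehyde 14 (not isolated), via mixed acetic anhydride 15 (not isolated)
Conditions: Ac2O (excess), Et3N (4 equiv), 120 °C, 12–16 h, N2
Reagents that add atoms: acetic anhydride, CC(=O)OC(C)=O
Why: Perkin–Oglialoro condensation, in which the enolate of mixed anhydride 15 adds to the formyl group of 14 (aldol addition), β-elimination gives the α-aryloxycinnamate, and acyl transfer from the ortho-acetoxy oxygen closes the lactone as the thermodynamic sink.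

Step 11
Reactants: 16 triumbelletin diacetate
Product: 17 triumbelletin, 7-hydroxy-8-(7-hydroxy-2-oxo-2H-chromen-8-yl)-3-[(2-oxo-2H-chromen-7-yl)oxy]-2H-chromen-2-one
Conditions: conc. HCl (cat.), MeOH/THF 1:1, 50 °C
Reagents that add atoms: none
Why: Acid-catalysed transesterification (methanolysis) removes the two phenolic acetates while the three lactones and the aryl vinyl ether, which are stable to acid, stay intact.

**Compound list**
1 | umbelliferone (7-hydroxy-2H-chromen-2-one) | O=c1ccc2ccc(O)cc2o1 | starting material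
2 | 7-hydroxy-8-iodo-2H-chromen-2-one | O=c1ccc2ccc(O)c(I)c2o1 | intermediate
3 | 8-iodo-7-methoxy-2H-chromen-2-one | COc1ccc2ccc(=O)oc2c1I | intermediate
4 | 2,4-dimethoxybenzaldehyde | COc1ccc(C=O)c(OC)c1 | starting material
5 | 2-(2,4-dimethoxyphenyl)-1,3-dioxolane | COc1ccc(C2OCCO2)c(OC)c1 | intermediate
6 | [3-(1,3-dioxolan-2-yl)-2,6-dimethoxyphenyl]lithium | [Li]c1c(OC)ccc(C2OCCO2)c1OC | intermediate (not isolated)
7 | 2-[3-(1,3-dioxolan-2-yl)-2,6-dimethoxyphenyl]-4,4,5,5-tetramethyl-1,3,2-dioxaborolane | COc1ccc(C2OCCO2)c(OC)c1B1OC(C)(C)C(C)(C)O1 | intermediate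
8 | 8-[3-(1,3-dioxolan-2-yl)-2,6-dimethoxyphenyl]-7-methoxy-2H-chromen-2-one | COc1ccc(C2OCCO2)c(OC)c1-c1c(OC)ccc2ccc(=O)oc12 | intermediate
9 | 2,4-dimethoxy-3-(7-methoxy-2-oxo-2H-chromen-8-yl)benzaldehyde | COc1ccc(C=O)c(OC)c1-c1c(OC)ccc2ccc(=O)oc12 | intermediate
10 | 2,4-dihydroxy-3-(7-hydroxy-2-oxo-2H-chromen-8-yl)benzaldehyde | O=Cc1ccc(O)c(-c2c(O)ccc3ccc(=O)oc23)c1O | intermediate
11 | tert-butyl bromoacetate | CC(C)(C)OC(=O)CBr | starting material
12 | tert-butyl 2-[(2-oxo-2H-chromen-7-yl)oxy]acetate | CC(C)(C)OC(=O)COc1ccc2ccc(=O)oc2c1 | intermediate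
13 | 2-[(2-oxo-2H-chromen-7-yl)oxy]acetic acid | OC(=O)COc1ccc2ccc(=O)oc2c1 | intermediate
14 | 2,4-diacetoxy-3-(7-acetoxy-2-oxo-2H-chromen-8-yl)benzaldehyde | CC(=O)Oc1ccc(C=O)c(OC(C)=O)c1-c1c(OC(C)=O)ccc2ccc(=O)oc12 | intermediate (not isolated)
15 | acetic 2-[(2-oxo-2H-chromen-7-yl)oxy]acetic anhydride | CC(=O)OC(=O)COc1ccc2ccc(=O)oc2c1 | intermediate (not isolated)
16 | 7-acetoxy-8-(7-acetoxy-2-oxo-2H-chromen-8-yl)-3-[(2-oxo-2H-chromen-7-yl)oxy]-2H-chromen-2-one | CC(=O)Oc1ccc2cc(Oc3ccc4ccc(=O)oc4c3)c(=O)oc2c1-c1c(OC(C)=O)ccc2ccc(=O)oc12 | intermediate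
17 | triumbelletin | O=c1ccc2ccc(Oc3cc4ccc(O)c(-c5c(O)ccc6ccc(=O)oc56)c4oc3=O)cc2o1 | target

**Count**
Total steps: 11. Longest linear sequence: 7 steps (3, 4, 5, 6, 7, 10, 11 from compound 4; equally 1, 2, 5, 6, 7, 10, 11 from compound 1).

**Three steps most likely to fail, each with a fallback**

Step 5 (tetra-ortho-substituted Suzuki coupling). The risks are protodeboronation of the electron-rich 2,6-dialkoxyaryl boronate and slow transmetalation of the hindered pinacol ester. The fallback sets out from 3 and puts the formyl group in after the biaryl bond. Compound 3 is coupled under the same Pd(OAc)2/SPhos/K3PO4 system with commercial 2,6-dimethoxyphenylboronic acid (COc1cccc(OC)c1B(O)O), the standard partner for this ligand, to give 8-(2,6-dimethoxyphenyl)-7-methoxy-2H-chromen-2-one F1. Rieche formylation (Cl2CHOMe, TiCl4, CH2Cl2, 0 °C) then attacks the only strongly activated position, on the dimethoxyphenyl ring ortho to one methoxy and para to the other; the two such positions are equivalent and the coumarin ring is deactivated. This comes back to the route at 9, and steps 3, 4 and 6 are no longer needed.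

Step 10 (Perkin condensation on a hindered, polyphenolic aldehyde). The risks are a low yield and competing condensation of acetic anhydride itself, which would give the 3-unsubstituted coumarin. The fallback sets out from 9 and separates ester formation from C–C bond formation. BCl3 (CH2Cl2, −78 to 0 °C) cleaves, by chelation, only the methoxy group ortho to the formyl group, giving 2-hydroxy-4-methoxy-3-(7-methoxy-2-oxo-2H-chromen-8-yl)benzaldehyde F2. The single free phenol is esterified with acid 13 (EDC·HCl, DMAP, CH2Cl2) to 6-formyl-3-methoxy-2-(7-methoxy-2-oxo-2H-chromen-8-yl)phenyl 2-[(2-oxo-2H-chromen-7-yl)oxy]acetate F3. DBU in MeCN at 60 °C then closes the ring by aldol condensation and dehydration to 7-methoxy-8-(7-methoxy-2-oxo-2H-chromen-8-yl)-3-[(2-oxo-2H-chromen-7-yl)oxy]-2H-chromen-2-one F4. BBr3 (CH2Cl2, −78 °C to rt) removes the two remaining methyl ethers; the ether oxygen between two sp2 carbons cannot be cleaved. This comes back at 17, and steps 7 and 11 are bypassed.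

Step 1 (iodination of umbelliferone). This is the only step whose regiochemistry is not enforced by the substrate; 6-iodo and 6,8-diiodo by-products may make purification difficult. The fallback sets out from 5 and fixes the iodine position by ortho-lithiation. Aryllithium 6, generated as in step 4, is quenched with I2 to give 2-(3-iodo-2,4-dimethoxyphenyl)-1,3-dioxolane F5. Hydrolysis with 1 M HCl/THF gives 3-iodo-2,4-dimethoxybenzaldehyde F6. BCl3 (CH2Cl2, −78 to 0 °C) removes only the methoxy group ortho to the aldehyde, giving 2-hydroxy-3-iodo-4-methoxybenzaldehyde F7. Heating F7 with ethyl (triphenylphosphoranylidene)acetate in N,N-diethylaniline at reflux gives, by Wittig olefination, ethyl (2E)-3-(2-hydroxy-3-iodo-4-methoxyphenyl)prop-2-enoate F8, which is not isolated; it isomerises thermally and lactonises with loss of ethanol. This comes back at 3, and steps 1 and 2 are no longer needed.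

**Further compounds**
F1 | step 5 | 8-(2,6-dimethoxyphenyl)-7-methoxy-2H-chromen-2-one | COc1cccc(OC)c1-c1c(OC)ccc2ccc(=O)oc12
F2 | step 10 | 2-hydroxy-4-methoxy-3-(7-methoxy-2-oxo-2H-chromen-8-yl)benzaldehyde | COc1ccc(C=O)c(O)c1-c1c(OC)ccc2ccc(=O)oc12
F3 | step 10 | 6-formyl-3-methoxy-2-(7-methoxy-2-oxo-2H-chromen-8-yl)phenyl 2-[(2-oxo-2H-chromen-7-yl)oxy]acetate | COc1ccc(C=O)c(OC(=O)COc2ccc3ccc(=O)oc3c2)c1-c1c(OC)ccc2ccc(=O)oc12
F4 | step 10 | 7-methoxy-8-(7-methoxy-2-oxo-2H-chromen-8-yl)-3-[(2-oxo-2H-chromen-7-yl)oxy]-2H-chromen-2-one | COc1ccc2cc(Oc3ccc4ccc(=O)oc4c3)c(=O)oc2c1-c1c(OC)ccc2ccc(=O)oc12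
F5 | step 1 | 2-(3-iodo-2,4-dimethoxyphenyl)-1,3-dioxolane | COc1ccc(C2OCCO2)c(OC)c1I
F6 | step 1 | 3-iodo-2,4-dimethoxybenzaldehyde | COc1ccc(C=O)c(OC)c1I
F7 | step 1 | 2-hydroxy-3-iodo-4-methoxybenzaldehyde | COc1ccc(C=O)c(O)c1I
F8 | step 1 | ethyl (2E)-3-(2-hydroxy-3-iodo-4-methoxyphenyl)prop-2-enoate | CCOC(=O)/C=C/c1ccc(OC)c(I)c1O
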